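The earlier runs and the new flask were computed with made-up constants, noise included.

A yield carried over from another run is the pitfall here, since over-reaction product at 30.0 min stands at 4.0 % in red and at 47.5 % in amber. A chance at a fork may travel better. A molecule of target either takes up a further coupling partner and becomes over-reaction product, or it is still target when the reaction stops.

| setting | red | amber | violet | flask |
|---|---|---|---|---|
| substrate | 0.25 M | 0.25 M | 0.50 M | 0.25 M |
| coupling partner | 0.45 equiv | 1.8 equiv | 0.90 equiv | 0.900 equiv |
| remark | run made earlier | run made earlier | run made earlier |  |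
| time |  |  |  | 50 min |

- share of over-reaction product in over-reaction product plus target at 1.5 min
- share of over-reaction product in over-reaction product plus target at 50 min

| run | time / min | over-reaction product / % | target / % |
|---|---|---|---|
| red | 1.50 | 1.0 | 0.7 |
| red | 5.00 | 3.0 | 1.4 |
| red | 8.00 | 3.0 | 1.7 |
| red | 12.0 | 5.5 | 1.9 |
| red | 20.0 | 4.6 | 1.9 |
| red | 25.0 | 5.5 | 1.3 |
| red | 30.0 | 4.0 | 2.4 |
| amber | 4.00 | 30.3 | 2.7 |
| amber | 8.00 | 40.2 | 1.6 |
| amber | 12.0 | 43.8 | 0.6 |
| amber | 15.0 | 44.6 | 1.4 |
| amber | 20.0 | 45.4 | 1.1 |
| amber | 25.0 | 46.1 | 1.2 |
| amber | 30.0 | 47.5 | 1.9 |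
| violet | 6.00 | 14.8 | 1.9 |
| violet | 12.0 | 15.6 | 3.3 |
| violet | 20.0 | 16.0 | 2.5 |
| violet | 25.0 | 16.1 | 2.0 |
| violet | 30.0 | 15.6 | 2.3 |

(each reading ± 0.5 percentage points)

- the analysis behind the earlier runs scatters by 0.5 percentage points, standard deviation

The violet table is the one to read, because its 0.90 equiv of coupling partner equals the flask's 0.900 equiv. Down its over-reaction product column, the rows from 12.0 min on differ by 0.5 percentage points, which is the scatter of a reading. Over the same rows its target column wanders between 2.0 % and 3.3 %, but from 20.0 min on it too stays within that scatter. Summed over those later rows, the end share, meaning the percentage of over-reaction product in over-reaction product plus target once both columns are flat, reads 87.5 %.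

This reckoning assumes that each step takes up coupling partner in a bimolecular encounter. Violet's c(substrate), twice the flask's, then runs the same course at equal equivalents on a faster clock, and the chance at the fork stays the same. So 50 min in the flask corresponds to 25.0 min in violet, inside the flat rows, and the flask should show the end share. Its 1.5 min corresponds to 0.750 min, earlier than violet's first row at 6.00 min, so this reckoning commits to no early figure.

The forecast, holding that “the flask should resemble violet with its clock doubled”, gave 56 % (range 42 % to 70 %) and 87 % (range 83 % to 90 %).

    substrate ⇌ intermediate A (K = 6.80, k = 0.192 /s)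
    coupling partner + intermediate A → intermediate B (k = 0.0205 /M/s)
    coupling partner + intermediate A → intermediate D (k = 0.00708 /M/s)
    intermediate B → intermediate C (k = 0.137 /s)
    coupling partner + intermediate D ⇌ intermediate E (K = 3.40 /M, k = 0.0356 /M/s)
    coupling partner + target → over-reaction product (k = 0.382 /M/s)
    coupling partner + intermediate C → target (k = 0.0334 /M/s)

The flask gives 70.9 % at 1.5 min and 88.7 % at 50 min, which is 1.2 points above the end share. At 50.0 min the flask's coupling partner, the limiting reagent, stands at 0 % of its charge. The neighbouring flask, charged with 0.62 M of substrate at the recipe's equivalents, is the second case. For its 15.7 % of over-reaction product, the end share of 87.5 % implies 2.24 % of target. That neighbouring flask holds 2.10 % of target, a share of 88.2 %. Its share at 1.5 min is 82.6 %, higher than the flask's 70.9 %.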